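## Structural features

The target is a chain of six oxygenated benzene rings, A to F, joined only by five diaryl ether bridges (A1–O–B1, B4–O–C1, C2–O–D1, D4–O–E1, E2–O–F1). It has no carbon chain and no stereocentre, so no question of neighbouring stereocentres arises. Ring A is a 2,4,6-trihydroxyphenoxy group, rings B and D are 3,5-dihydroxy-1,4-phenylenedioxy units, rings C and E each carry five contiguous oxygens (ether oxygens at positions 1 and 2, hydroxyls at 3 to 5, hydrogen at 6), and ring F is a 3,4,5-trihydroxyphenoxy group; B–C and D–E are therefore one repeat unit used twice. The sixteen free hydroxyls, above all the pyrogallol-type arrays of rings C, E and F, are oxidised readily by air and base, whereas the diaryl ethers are robust, so the polyphenol should be unveiled only in a last, neutral step. The real difficulty is that every ether oxygen sits on at least one carbon flanked by two oxygen-bearing ring carbons: B4–O–C1 and D4–O–E1 join a carbon with two ortho oxygens to a carbon with one, a pattern that arene C–O coupling serves badly, and rings C and E need five oxygens placed without regiochemical ambiguity. The other three ethers are easier, because one partner carbon (B1, D1, F1) has two ortho hydrogens and stands para to an oxygen that can be masked as a formyl group. The key step uses the fact that in ring C the carbons C2 to C5 all bear oxygen and correspond to the four carbons of a squarate ester, while C1 (with the B4 oxygen) and C6 (with hydrogen) correspond to a 1-aryloxyvinyl group; ring E has the same make-up.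

## Logic of the disconnections

38 ⇒ 37. The fifteen benzylic O–C bonds are cut. The free polyphenol is polar and air-sensitive, so all earlier chemistry is run on benzyl ethers, which are soluble and not oxidisable. The forward step must be one exhaustive, neutral hydrogenolysis that leaves the diaryl ethers alone.

37 ⇒ 34 + 7 (through 36 and 35). The F4–O bond is traced back to a formyl carbon, and the E2–O–F1 ether is cut between oxygen and F1. F1 has two ortho hydrogens and in 7 lies para to the formyl group, so the hindered E2 phenol meets an unhindered, activated C–Br bond. Ring F then comes from the same bromide as rings B and D. The forward demand is a copper coupling that accepts a phenol flanked by an aryloxy and a benzyloxy group, and an oxidation that touches only the aldehyde.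

34 ⇒ 33. The benzyl O–C bond at E5 is cut. This exposes the hydroquinone that the ring expansion delivers. The forward step must tell the E5 hydroxyl (one ortho substituent) from the E2 hydroxyl (two).

33 ⇒ 29 + 17. Ring E is opened at E1–E2 and E5–E6, the same cut as in ring C. This removes a pentaoxygenated ring and the hindered D4–O–E1 ether at once. The forward demand is that of the key step, now on a tetramer.

29 ⇒ 25 + 11 (through 28, 27 and 26). The C–Sn bond, then the two vinyl carbons, are removed back to the D4 phenol. The two-carbon unit comes from 11. The forward steps must place tin on the oxygen-bearing carbon and must use n-BuLi without harming benzyl ethers.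

25 ⇒ 22 + 7 (through 24 and 23). The D4–O bond goes back to a formyl carbon, and the C2–O–D1 ether is cut at D1. A more convergent union, in which rings D to F would arrive together as one aryl halide, was weighed against this. It would force ring D to carry its halide through two organolithium steps and would pair the hindered phenol with a large, unactivated partner. The small activated bromide 7 was preferred at the cost of a longer linear sequence.

22 ⇒ 21. The benzyl O–C bond at C5 is cut, for the same reason and with the same demand as 34 ⇒ 33.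

21 ⇒ 15 + 17. Ring C is cut at C1–C2 and C5–C6. Five oxygens and the crowded B4–O–C1 ether are thereby reduced to a squarate and a vinyl ether, and the regiochemistry is fixed by connectivity. The forward step needs a single addition to 17 and a ring opening that turns the vinyl group toward the ketene.

15 ⇒ 10 + 11 (through 14, 13 and 12). As for 29; the precursor is kept as the 1-stannylvinyl ether. Its preparation is tightened by choosing a palladium-catalysed hydrostannation for the regiochemistry and by not storing the ynol ether.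

10 ⇒ 4 + 7 (through 9 and 8). The B4–O bond goes back to a formyl carbon, and the A1–O–B1 ether is cut at B1, so that the hindered ring A phenol is the nucleophile.

4 ⇒ 1 (through 3 and 2); 7 ⇒ 5 + two equivalents of 6; 17 ⇒ 16 + two equivalents of 6. Benzyl O–C bonds and aryl C–O bonds are cut back to purchased materials. The demands are O- over C-benzylation in 1, displacement of both fluorides but not the bromide in 5, and removal of water in the twofold esterification of 16.

## Other disconnections considered

Alternative 1: Both ether bonds at ring E (O–E1 and O–E2) are cut. 4,5-Dichloro-1,2,3-trimethoxybenzene A1 would be used as its cyclopentadienylruthenium hexafluorophosphate complex A2, [(C5H5)Ru(η6-arene)]PF6. A2 would take first the D4 phenoxide of the tetramer phenol 25 at E1, then the phenoxide of 3,4,5-tris(benzyloxy)phenol A3 at E2, to give the complexed hexamer A4.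
- In favour: η6-coordination to the cationic metal makes chloroarene substitution possible near room temperature even with hindered phenoxides, and two ethers form in one pot from two sizeable pieces.
- Against: the two chlorides are neighbours and almost equally activated, so site selection rests on sterics alone. The second displacement must occur at a carbon flanked by methoxy and the new bulky aryloxy group. Ring E has to carry methyl ethers (the phenyl rings of benzyl groups would compete for the metal), so after removal of ruthenium from A4 three methyl ethers must be cleaved with BBr3 next to thirteen benzyl ethers. The metal is stoichiometric. Ring C is not addressed, so 25 is still needed.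
- Comparison: on step economy this alternative is the better one for the second half, since it would replace steps 13 to 18 by about four operations. On mechanism it trades a pericyclic step whose regiochemistry is fixed by connectivity for an ionic substitution whose regiochemistry is kinetic. On structure it gives up the all-benzyl end game.

Alternative 2: The A1–A2 carbon–carbon bond is cut, so ring A becomes an acyclic chain on the B1 oxygen. Mg(OMe)2 would form the chelated enolate at the aryloxymethyl carbon of methyl (E)-3-benzyloxy-5-oxo-6-aryloxyhex-2-enoate A5; Claisen attack on the ester carbon, loss of methanol and enolisation would give hexamer A6.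
- In favour: the hindered A1–O bond exists before the ring does, so no coupling of a 2,4,6-trioxygenated phenol is needed, and A6 needs only hydrogenolysis.
- Against: ring A is the least demanding ring (two steps from a purchased aldehyde plus a well-behaved coupling in the chosen plan), yet the key step would be spent on it at the very end on a pentamer. O-acylation through the ketone enolate oxygen competes with C-acylation, and the more acidic C4 methylene is deprotonated first. Rings C and E remain unsolved, and building A5 on the B1 oxygen costs several steps.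
- Comparison: it is the equal of the chosen plan in the final deprotection and better in avoiding one hindered ether coupling and any C-benzylation risk on ring A. It is weaker on structure (it does not touch the hard rings) and probably longer by two or three steps.

Alternative 3: The O–C1 and O–C2 bonds are cut. 3-Benzyloxy-4,5-dibromo-o-benzoquinone A7 would lose its two bromides by addition–elimination, first to the phenoxide of dimer phenol 10 and then to that of the D-to-F trimer phenol A8, to give the quinone hexamer A9.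
- In favour: it is the most convergent plan (two, one and three rings), uses no metal and no organolithium, and hydrogenation of A9 would reduce the quinone and remove the benzyl groups together.
- Against: A7 is a strong oxidant and the two phenoxides are among the most electron-rich imaginable, so electron transfer and oxidative coupling are expected to compete. The first nucleophile is the hindered one and must choose between two vinylogous acyl bromides, with conjugate addition at C6 as a further path. A8 contains ring E, so the pentaoxygenated-ring problem returns.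
- Comparison: on step economy and longest linear sequence it is better than the chosen plan. On mechanism the chosen plan is safer, because ring C forms under neutral thermal conditions from non-oxidising partners and no regioisomer is possible.

Key step: step 9

Remark on the chemistry: compounds 1, 5, 6, 11 and 16 are taken as purchased, and benzyl alcohol 6 is consumed twice in each of steps 3 and 8. The squarate adducts 19 and 31 have one stereocentre each and form as racemates, which is of no consequence because that centre is lost on ring opening.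

## Route

Step 1
Reactants: 1 2,4,6-trihydroxybenzaldehyde
Product: 2 2,4,6-tris(benzyloxy)benzaldehyde
Conditions: BnBr, K2CO3, DMF, 60 °C
Reagents that add atoms: benzyl bromide, BrCc1ccccc1
Why: Williamson ether synthesis; the formyl group tempers the nucleophilicity of the ring carbons, so O-benzylation should prevail over C-benzylation, and excess halide with warming carries the two hydrogen-bonded ortho hydroxyls through.

Step 2
Reactants: 2 2,4,6-tris(benzyloxy)benzaldehyde
Product: 4 2,4,6-tris(benzyloxy)phenol, via formate ester 3 (not isolated)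
Conditions: mCPBA, CH2Cl2, 0 °C; then K2CO3 (cat.), MeOH, rt
Reagents that add atoms: mCPBA, OOC(=O)c1cccc(Cl)c1
Why: Baeyer–Villiger oxidation of an electron-rich benzaldehyde: the trialkoxyaryl group migrates in the peracid adduct to give formate 3, which catalytic carbonate in methanol cleaves to the phenol in the same flask.

Step 3
Reactants: 5 4-bromo-2,6-difluorobenzaldehyde; 6 benzyl alcohol (2 equiv in all)
Product: 7 2,6-bis(benzyloxy)-4-bromobenzaldehyde
Conditions: BnOH (2.2 equiv), NaH (2.2 equiv), THF–DMF, 0 to 50 °C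
Reagents that add atoms: benzyl alcohol (second equivalent of 6), OCc1ccccc1
Why: Twofold nucleophilic aromatic substitution by sodium benzyl oxide: both fluorides are ortho to the formyl group and should be displaced one after the other far faster than the para bromide, which is kept as the handle for the later ether couplings.

Step 4
Reactants: 4 2,4,6-tris(benzyloxy)phenol; 7 2,6-bis(benzyloxy)-4-bromobenzaldehyde
Product: 8 dimer AB aldehyde (formyl at B4)
Conditions: CuI (10 mol %), picolinic acid (20 mol %), K3PO4, DMSO, 90 °C, Ar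
Reagents that add atoms: none
Why: Ullmann-type copper-catalysed diaryl ether synthesis: the hindered phenol 4 is the nucleophile, and the electrophilic carbon of 7 has two ortho hydrogens and a para formyl group; picolinic acid is a ligand suited to 2,6-disubstituted phenols.

Step 5
Reactants: 8 dimer AB aldehyde
Product: 10 dimer AB phenol (free B4 hydroxyl), via formate ester 9 (not isolated)
Conditions: mCPBA (1.1 equiv), CH2Cl2, 0 °C; then K2CO3 (cat.), MeOH–THF, rt
Reagents that add atoms: mCPBA, OOC(=O)c1cccc(Cl)c1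
Why: Baeyer–Villiger oxidation as in step 2; the 2,6-dialkoxy-4-aryloxyphenyl group migrates readily, and the peracid is kept near one equivalent at 0 °C to spare the alkoxy-rich rings.

Step 6
Reactants: 10 dimer AB phenol; 11 trichloroethylene
Product: 12 dimer AB (E)-1,2-dichlorovinyl ether
Conditions: K2CO3, DMF, 70 °C (closed system)
Reagents that add atoms: none
Why: Carbonate converts trichloroethylene into dichloroacetylene, to which the phenoxide adds in anti fashion to give the (E)-1,2-dichlorovinyl ether, the established entry to aryl ynol ethers; the linear electrophile should tolerate the two ortho benzyloxy groups.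

Step 7
Reactants: 12 dimer AB (E)-1,2-dichlorovinyl ether
Product: 15 dimer AB 1-(tributylstannyl)vinyl ether, via lithium acetylide 13 (not isolated), via ethynyl ether 14 (not isolated)
Conditions: n-BuLi (2.2 equiv), THF, −78 °C; aq NH4Cl; then Bu3SnH, Pd(PPh3)4 (3 mol %), THF, 0 °C to rt
Reagents that add atoms: tributyltin hydride, CCCC[SnH](CCCC)CCCC
Why: n-BuLi removes the vinylic proton, chloride is lost and chlorine–lithium exchange gives acetylide 13, which is protonated to ynol ether 14; zerovalent palladium then catalyses syn hydrostannation, which in ynol ethers places tin on the oxygen-bearing carbon, and the labile alkyne is not stored.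

Step 8
Reactants: 16 squaric acid; 6 benzyl alcohol (2 equiv consumed)
Product: 17 dibenzyl squarate
Conditions: BnOH (2.5 equiv), toluene, reflux, Dean–Stark
Reagents that add atoms: benzyl alcohol (second equivalent of 6), OCc1ccccc1
Why: Twofold esterification of the strongly acidic vinylogous diacid with azeotropic removal of water, the standard route to dialkyl squarates.

Step 9
Reactants: 15 dimer AB 1-(tributylstannyl)vinyl ether; 17 dibenzyl squarate
Product: 21 trimer ABC hydroquinone with free C2 and C5 hydroxyls, via vinyllithium 18 (not isolated), via hydroxycyclobutenone 19 (not isolated), via dienylketene 20 (not isolated)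
Conditions: n-BuLi (0.95 equiv), THF, −78 °C; added to 17 (1.3 equiv), THF, −78 °C; aq NH4Cl, −78 °C; then p-xylene, 138 °C, Ar
Reagents that add atoms: none
Why: Tin–lithium exchange with a slight deficit of n-BuLi converts 15 into the 1-aryloxyvinyllithium 18 (Bu4Sn is inert), which adds once to a ring carbonyl of 17 and so forms the C1–C2 bond; a cold, nearly neutral quench gives the racemic carbinol 19. In hot xylene 19 undergoes the thermal conrotatory 4π ring opening of the Moore rearrangement, and because the hydroxyl, the donor on the breaking bond, rotates outward, the vinyl group turns inward and the (Z)-dienylketene 20 results. 20 closes by a thermally allowed disrotatory 6π electrocyclisation between the ketene carbon and the vinyl CH2 carbon, which forms the C5–C6 bond and the six-membered carbocycle of ring C, and the cyclohexadienone so formed enolises to hydroquinone 21. The closest known reaction type is the ring expansion of 4-alkenyl- and 4-(1-alkoxyalkenyl)-4-hydroxycyclobutenones from dialkyl squarates to alkoxy-substituted hydroquinones. No stereocentre is created in 21, and the one in 19 is erased on ring opening. Mono-addition is secured by adding 18 to an excess of 17 at −78 °C and by the lower electrophilicity of the vinylogous ester carbonyl left in the lithium alkoxide; six-ring closure is secured because the inward vinyl terminus is the only π partner within reach of the ketene. The regiochemistry of ring C follows from connectivity alone: the squarate carbons become C2 to C5 with their oxygens, the vinyl carbons become C1 (with the B4 oxygen) and C6 (with hydrogen). Air is excluded because the pentaoxygenated hydroquinone is easily oxidised to the quinone.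

Step 10
Reactants: 21 trimer ABC hydroquinone
Product: 22 trimer ABC phenol with free C2 hydroxyl and benzyl ethers at C3 to C5
Conditions: BnBr (1.05 equiv), K2CO3, acetone (degassed), rt, Ar
Reagents that add atoms: benzyl bromide, BrCc1ccccc1
Why: Williamson monoalkylation under steric control: the C5 hydroxyl has one ortho substituent and a hydrogen neighbour, whereas the C2 hydroxyl lies between the bulky ring B aryloxy group and a benzyloxy group, so one equivalent of halide should take C5.

Step 11
Reactants: 22 trimer ABC phenol; 7 2,6-bis(benzyloxy)-4-bromobenzaldehyde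
Product: 23 tetramer ABCD aldehyde (formyl at D4)
Conditions: CuI (20 mol %), picolinic acid (40 mol %), K3PO4, DMSO–toluene, 90 °C, Ar
Reagents that add atoms: none
Why: Ullmann-type coupling as in step 4; the C2 phenol is hindered, but 7 offers an unhindered, formyl-activated C–Br bond, which is the reason for bringing ring D in as this small aldehyde.

Step 12
Reactants: 23 tetramer ABCD aldehyde
Product: 25 tetramer ABCD phenol (free D4 hydroxyl), via formate ester 24 (not isolated)
Conditions: mCPBA (1.1 equiv), CH2Cl2, 0 °C; then K2CO3 (cat.), MeOH–THF, rt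
Reagents that add atoms: mCPBA, OOC(=O)c1cccc(Cl)c1
Why: Baeyer–Villiger oxidation and methanolysis as in step 5, turning the D4 formyl group into the D4 hydroxyl; the aldehyde should react with the peracid much faster than the alkoxy-rich rings at 0 °C.

Step 13
Reactants: 25 tetramer ABCD phenol; 11 trichloroethylene
Product: 26 tetramer ABCD (E)-1,2-dichlorovinyl ether
Conditions: K2CO3, DMF, 70 °C (closed system)
Reagents that add atoms: none
Why: Same addition of the phenoxide to dichloroacetylene generated in the flask as in step 6.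

Step 14
Reactants: 26 tetramer ABCD (E)-1,2-dichlorovinyl ether
Product: 29 tetramer ABCD 1-(tributylstannyl)vinyl ether, via lithium acetylide 27 (not isolated), via ethynyl ether 28 (not isolated)
Conditions: n-BuLi (2.2 equiv), THF, −78 °C; aq NH4Cl; then Bu3SnH, Pd(PPh3)4 (3 mol %), THF, 0 °C to rt
Reagents that add atoms: tributyltin hydride, CCCC[SnH](CCCC)CCCC
Why: Elimination and chlorine–lithium exchange to the acetylide, protonation, and palladium-catalysed syn hydrostannation with tin on the oxygen-bearing carbon, as in step 7.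

Step 15
Reactants: 29 tetramer ABCD 1-(tributylstannyl)vinyl ether; 17 dibenzyl squarate
Product: 33 pentamer ABCDE hydroquinone with free E2 and E5 hydroxyls, via vinyllithium 30 (not isolated), via hydroxycyclobutenone 31 (not isolated), via dienylketene 32 (not isolated)
Conditions: n-BuLi (0.95 equiv), THF, −78 °C; added to 17 (1.3 equiv), THF, −78 °C; aq NH4Cl, −78 °C; then p-xylene, 138 °C, Ar
Reagents that add atoms: none
Why: Second use of the Moore ring expansion with the mechanism and controls of step 9: addition forms E1–E2, conrotatory opening with outward hydroxyl gives ketene 32, and 6π closure forms E5–E6 and ring E.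

Step 16
Reactants: 33 pentamer ABCDE hydroquinone
Product: 34 pentamer ABCDE phenol with free E2 hydroxyl and benzyl ethers at E3 to E5
Conditions: BnBr (1.05 equiv), K2CO3, acetone (degassed), rt, Ar
Reagents that add atoms: benzyl bromide, BrCc1ccccc1
Why: Sterically controlled Williamson monoalkylation of the less hindered E5 hydroxyl, as in step 10.

Step 17
Reactants: 34 pentamer ABCDE phenol; 7 2,6-bis(benzyloxy)-4-bromobenzaldehyde
Product: 35 hexamer aldehyde (formyl at F4)
Conditions: CuI (20 mol %), picolinic acid (40 mol %), K3PO4, DMSO–toluene, 90 °C, Ar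
Reagents that add atoms: none
Why: Ullmann-type coupling as in step 11; ring F enters as the same activated bromide, its formyl group standing for the F4 oxygen.

Step 18
Reactants: 35 hexamer aldehyde
Product: 37 hexamer phenol with free F4 hydroxyl and fifteen benzyl ethers, via formate ester 36 (not isolated)
Conditions: mCPBA (1.1 equiv), CH2Cl2, 0 °C; then K2CO3 (cat.), MeOH–THF, rt
Reagents that add atoms: mCPBA, OOC(=O)c1cccc(Cl)c1
Why: Baeyer–Villiger oxidation and methanolysis as in steps 5 and 12.

Step 19
Reactants: 37 hexamer phenol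
Product: 38 CNP0114537.0
Conditions: H2 (1 atm), Pd/C, THF–MeOH, rt; filtration under Ar
Reagents that add atoms: none
Why: Hydrogenolysis of aryl benzyl ethers over Pd/C is neutral and leaves diaryl ethers and arene rings untouched; air is excluded during filtration because the free polyphenol is oxidised easily.

## Compound list

1 | 2,4,6-trihydroxybenzaldehyde | O=Cc1c(O)cc(O)cc1O | starting material
2 | 2,4,6-tris(benzyloxy)benzaldehyde | O=Cc1c(OCc2ccccc2)cc(OCc2ccccc2)cc1OCc2ccccc2 | intermediate
3 | 2,4,6-tris(benzyloxy)phenyl formate | O=COc1c(OCc2ccccc2)cc(OCc2ccccc2)cc1OCc2ccccc2 | intermediate (not isolated)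
4 | 2,4,6-tris(benzyloxy)phenol | Oc1c(OCc2ccccc2)cc(OCc2ccccc2)cc1OCc2ccccc2 | intermediate
5 | 4-bromo-2,6-difluorobenzaldehyde | O=Cc1c(F)cc(Br)cc1F | starting material
6 | benzyl alcohol | OCc1ccccc1 | starting material
7 | 2,6-bis(benzyloxy)-4-bromobenzaldehyde | O=Cc1c(OCc2ccccc2)cc(Br)cc1OCc2ccccc2 | intermediate
8 | dimer AB aldehyde, 2,6-bis(benzyloxy)-4-[2,4,6-tris(benzyloxy)phenoxy]benzaldehyde | c9ccccc9COc1cc(OCc9ccccc9)c(Oc2cc(OCc9ccccc9)c(C=O)c(OCc9ccccc9)c2)c(OCc9ccccc9)c1 | intermediate
9 | dimer AB formate, 2,6-bis(benzyloxy)-4-[2,4,6-tris(benzyloxy)phenoxy]phenyl formate | c9ccccc9COc1cc(OCc9ccccc9)c(Oc2cc(OCc9ccccc9)c(OC=O)c(OCc9ccccc9)c2)c(OCc9ccccc9)c1 | intermediate (not isolated)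
10 | dimer AB phenol, 2,6-bis(benzyloxy)-4-[2,4,6-tris(benzyloxy)phenoxy]phenol | c9ccccc9COc1cc(OCc9ccccc9)c(Oc2cc(OCc9ccccc9)c(O)c(OCc9ccccc9)c2)c(OCc9ccccc9)c1 | intermediate
11 | trichloroethylene | ClC=C(Cl)Cl | starting material
12 | dimer AB (E)-1,2-dichlorovinyl ether at the B4 oxygen | c9ccccc9COc1cc(OCc9ccccc9)c(Oc2cc(OCc9ccccc9)c(O/C(Cl)=C\Cl)c(OCc9ccccc9)c2)c(OCc9ccccc9)c1 | intermediate
13 | lithium acetylide of the dimer AB ethynyl ether | c9ccccc9COc1cc(OCc9ccccc9)c(Oc2cc(OCc9ccccc9)c(OC#C[Li])c(OCc9ccccc9)c2)c(OCc9ccccc9)c1 | intermediate (not isolated)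
14 | dimer AB ethynyl ether at the B4 oxygen | c9ccccc9COc1cc(OCc9ccccc9)c(Oc2cc(OCc9ccccc9)c(OC#C)c(OCc9ccccc9)c2)c(OCc9ccccc9)c1 | intermediate (not isolated)
15 | dimer AB 1-(tributylstannyl)vinyl ether at the B4 oxygen | c9ccccc9COc1cc(OCc9ccccc9)c(Oc2cc(OCc9ccccc9)c(OC(=C)[Sn](CCCC)(CCCC)CCCC)c(OCc9ccccc9)c2)c(OCc9ccccc9)c1 | intermediate
16 | squaric acid | OC1=C(O)C(=O)C1=O | starting material
17 | dibenzyl squarate, 3,4-bis(benzyloxy)cyclobut-3-ene-1,2-dione | O=C1C(=O)C(OCc2ccccc2)=C1OCc2ccccc2 | intermediate
18 | dimer AB 1-lithiovinyl ether | c9ccccc9COc1cc(OCc9ccccc9)c(Oc2cc(OCc9ccccc9)c(OC(=C)[Li])c(OCc9ccccc9)c2)c(OCc9ccccc9)c1 | intermediate (not isolated)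
19 | racemic 2,3-bis(benzyloxy)-4-hydroxy-4-[1-(dimer AB B4-oxy)vinyl]cyclobut-2-en-1-one | c9ccccc9COc1cc(OCc9ccccc9)c(Oc2cc(OCc9ccccc9)c(OC(=C)C3(O)C(=O)C(OCc9ccccc9)=C3OCc9ccccc9)c(OCc9ccccc9)c2)c(OCc9ccccc9)c1 | intermediate (not isolated)
20 | (Z)-dienylketene from 19, 2,3-bis(benzyloxy)-4-hydroxy-5-(dimer AB B4-oxy)hexa-1,3,5-trien-1-one | c9ccccc9COc1cc(OCc9ccccc9)c(Oc2cc(OCc9ccccc9)c(OC(=C)/C(O)=C(OCc9ccccc9)\C(OCc9ccccc9)=C=O)c(OCc9ccccc9)c2)c(OCc9ccccc9)c1 | intermediate (not isolated)
21 | trimer ABC hydroquinone, free hydroxyls at C2 and C5, benzyl ethers at C3 and C4 | c9ccccc9COc1cc(OCc9ccccc9)c(Oc2cc(OCc9ccccc9)c(Oc3cc(O)c(OCc9ccccc9)c(OCc9ccccc9)c3O)c(OCc9ccccc9)c2)c(OCc9ccccc9)c1 | intermediate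
22 | trimer ABC phenol, free hydroxyl at C2, benzyl ethers at C3 to C5 | c9ccccc9COc1cc(OCc9ccccc9)c(Oc2cc(OCc9ccccc9)c(Oc3cc(OCc9ccccc9)c(OCc9ccccc9)c(OCc9ccccc9)c3O)c(OCc9ccccc9)c2)c(OCc9ccccc9)c1 | intermediate
23 | tetramer ABCD aldehyde, formyl at D4, ten benzyl ethers | c9ccccc9COc1cc(OCc9ccccc9)c(Oc2cc(OCc9ccccc9)c(Oc3cc(OCc9ccccc9)c(OCc9ccccc9)c(OCc9ccccc9)c3Oc3cc(OCc9ccccc9)c(C=O)c(OCc9ccccc9)c3)c(OCc9ccccc9)c2)c(OCc9ccccc9)c1 | intermediate
24 | tetramer ABCD formate at D4 | c9ccccc9COc1cc(OCc9ccccc9)c(Oc2cc(OCc9ccccc9)c(Oc3cc(OCc9ccccc9)c(OCc9ccccc9)c(OCc9ccccc9)c3Oc3cc(OCc9ccccc9)c(OC=O)c(OCc9ccccc9)c3)c(OCc9ccccc9)c2)c(OCc9ccccc9)c1 | intermediate (not isolated)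
25 | tetramer ABCD phenol, free hydroxyl at D4 | c9ccccc9COc1cc(OCc9ccccc9)c(Oc2cc(OCc9ccccc9)c(Oc3cc(OCc9ccccc9)c(OCc9ccccc9)c(OCc9ccccc9)c3Oc3cc(OCc9ccccc9)c(O)c(OCc9ccccc9)c3)c(OCc9ccccc9)c2)c(OCc9ccccc9)c1 | intermediate
26 | tetramer ABCD (E)-1,2-dichlorovinyl ether at the D4 oxygen | c9ccccc9COc1cc(OCc9ccccc9)c(Oc2cc(OCc9ccccc9)c(Oc3cc(OCc9ccccc9)c(OCc9ccccc9)c(OCc9ccccc9)c3Oc3cc(OCc9ccccc9)c(O/C(Cl)=C\Cl)c(OCc9ccccc9)c3)c(OCc9ccccc9)c2)c(OCc9ccccc9)c1 | intermediate
27 | lithium acetylide of the tetramer ABCD ethynyl ether | c9ccccc9COc1cc(OCc9ccccc9)c(Oc2cc(OCc9ccccc9)c(Oc3cc(OCc9ccccc9)c(OCc9ccccc9)c(OCc9ccccc9)c3Oc3cc(OCc9ccccc9)c(OC#C[Li])c(OCc9ccccc9)c3)c(OCc9ccccc9)c2)c(OCc9ccccc9)c1 | intermediate (not isolated)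
28 | tetramer ABCD ethynyl ether at the D4 oxygen | c9ccccc9COc1cc(OCc9ccccc9)c(Oc2cc(OCc9ccccc9)c(Oc3cc(OCc9ccccc9)c(OCc9ccccc9)c(OCc9ccccc9)c3Oc3cc(OCc9ccccc9)c(OC#C)c(OCc9ccccc9)c3)c(OCc9ccccc9)c2)c(OCc9ccccc9)c1 | intermediate (not isolated)
29 | tetramer ABCD 1-(tributylstannyl)vinyl ether at the D4 oxygen | c9ccccc9COc1cc(OCc9ccccc9)c(Oc2cc(OCc9ccccc9)c(Oc3cc(OCc9ccccc9)c(OCc9ccccc9)c(OCc9ccccc9)c3Oc3cc(OCc9ccccc9)c(OC(=C)[Sn](CCCC)(CCCC)CCCC)c(OCc9ccccc9)c3)c(OCc9ccccc9)c2)c(OCc9ccccc9)c1 | intermediate
30 | tetramer ABCD 1-lithiovinyl ether | c9ccccc9COc1cc(OCc9ccccc9)c(Oc2cc(OCc9ccccc9)c(Oc3cc(OCc9ccccc9)c(OCc9ccccc9)c(OCc9ccccc9)c3Oc3cc(OCc9ccccc9)c(OC(=C)[Li])c(OCc9ccccc9)c3)c(OCc9ccccc9)c2)c(OCc9ccccc9)c1 | intermediate (not isolated)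
31 | racemic 2,3-bis(benzyloxy)-4-hydroxy-4-[1-(tetramer ABCD D4-oxy)vinyl]cyclobut-2-en-1-one | c9ccccc9COc1cc(OCc9ccccc9)c(Oc2cc(OCc9ccccc9)c(Oc3cc(OCc9ccccc9)c(OCc9ccccc9)c(OCc9ccccc9)c3Oc3cc(OCc9ccccc9)c(OC(=C)C4(O)C(=O)C(OCc9ccccc9)=C4OCc9ccccc9)c(OCc9ccccc9)c3)c(OCc9ccccc9)c2)c(OCc9ccccc9)c1 | intermediate (not isolated)
32 | (Z)-dienylketene from 31 | c9ccccc9COc1cc(OCc9ccccc9)c(Oc2cc(OCc9ccccc9)c(Oc3cc(OCc9ccccc9)c(OCc9ccccc9)c(OCc9ccccc9)c3Oc3cc(OCc9ccccc9)c(OC(=C)/C(O)=C(OCc9ccccc9)\C(OCc9ccccc9)=C=O)c(OCc9ccccc9)c3)c(OCc9ccccc9)c2)c(OCc9ccccc9)c1 | intermediate (not isolated)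
33 | pentamer ABCDE hydroquinone, free hydroxyls at E2 and E5, benzyl ethers at E3 and E4 | c9ccccc9COc1cc(OCc9ccccc9)c(Oc2cc(OCc9ccccc9)c(Oc3cc(OCc9ccccc9)c(OCc9ccccc9)c(OCc9ccccc9)c3Oc3cc(OCc9ccccc9)c(Oc4cc(O)c(OCc9ccccc9)c(OCc9ccccc9)c4O)c(OCc9ccccc9)c3)c(OCc9ccccc9)c2)c(OCc9ccccc9)c1 | intermediate
34 | pentamer ABCDE phenol, free hydroxyl at E2, benzyl ethers at E3 to E5 | c9ccccc9COc1cc(OCc9ccccc9)c(Oc2cc(OCc9ccccc9)c(Oc3cc(OCc9ccccc9)c(OCc9ccccc9)c(OCc9ccccc9)c3Oc3cc(OCc9ccccc9)c(Oc4cc(OCc9ccccc9)c(OCc9ccccc9)c(OCc9ccccc9)c4O)c(OCc9ccccc9)c3)c(OCc9ccccc9)c2)c(OCc9ccccc9)c1 | intermediate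
35 | hexamer aldehyde, formyl at F4, fifteen benzyl ethers | c9ccccc9COc1cc(OCc9ccccc9)c(Oc2cc(OCc9ccccc9)c(Oc3cc(OCc9ccccc9)c(OCc9ccccc9)c(OCc9ccccc9)c3Oc3cc(OCc9ccccc9)c(Oc4cc(OCc9ccccc9)c(OCc9ccccc9)c(OCc9ccccc9)c4Oc4cc(OCc9ccccc9)c(C=O)c(OCc9ccccc9)c4)c(OCc9ccccc9)c3)c(OCc9ccccc9)c2)c(OCc9ccccc9)c1 | intermediate
36 | hexamer formate at F4 | c9ccccc9COc1cc(OCc9ccccc9)c(Oc2cc(OCc9ccccc9)c(Oc3cc(OCc9ccccc9)c(OCc9ccccc9)c(OCc9ccccc9)c3Oc3cc(OCc9ccccc9)c(Oc4cc(OCc9ccccc9)c(OCc9ccccc9)c(OCc9ccccc9)c4Oc4cc(OCc9ccccc9)c(OC=O)c(OCc9ccccc9)c4)c(OCc9ccccc9)c3)c(OCc9ccccc9)c2)c(OCc9ccccc9)c1 | intermediate (not isolated)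
37 | hexamer phenol, free hydroxyl at F4, fifteen benzyl ethers | c9ccccc9COc1cc(OCc9ccccc9)c(Oc2cc(OCc9ccccc9)c(Oc3cc(OCc9ccccc9)c(OCc9ccccc9)c(OCc9ccccc9)c3Oc3cc(OCc9ccccc9)c(Oc4cc(OCc9ccccc9)c(OCc9ccccc9)c(OCc9ccccc9)c4Oc4cc(OCc9ccccc9)c(O)c(OCc9ccccc9)c4)c(OCc9ccccc9)c3)c(OCc9ccccc9)c2)c(OCc9ccccc9)c1 | intermediate
38 | CNP0114537.0 | Oc1cc(O)c(Oc2cc(O)c(Oc3cc(O)c(O)c(O)c3Oc3cc(O)c(Oc4cc(O)c(O)c(O)c4Oc4cc(O)c(O)c(O)c4)c(O)c3)c(O)c2)c(O)c1 | target

## Step count and least certain steps

Total steps: 19. Longest linear sequence: 17 steps (steps 1, 2, 4 to 7 and 9 to 19); steps 3 and 8 make the two shared building blocks 7 and 17.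

Step 9 (key step; the same holds for step 15). The vinyllithium may decompose before it adds, by loss of aryloxide from the carbenoid-like carbon or by proton transfer from a flanking benzylic CH2 followed by Wittig rearrangement. Double addition to the squarate, hydrolysis of the enol ether in the quench, or capture of the ketene by the hydroxyl instead of electrocyclisation are further risks, and the hydroquinone may be oxidised on handling.
Fallback, from 10 back to the route at 22: ring C is attached by arene coupling instead. Purchased 5-bromobenzene-1,2,3-triol would be perbenzylated to 5-bromo-1,2,3-tris(benzyloxy)benzene F1 and formylated under Vilsmeier–Haack conditions (POCl3, DMF) next to bromine to give 6-bromo-2,3,4-tris(benzyloxy)benzaldehyde F2. F2 would be coupled with 10 (CuI, picolinic acid, K3PO4, DMSO, 110 °C) to the trimer ABC aldehyde with formyl at C2 F3; Baeyer–Villiger oxidation and methanolysis of F3 would give 22 directly, since C5 already carries its benzyl ether.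

Step 7 (and step 14). The hydrostannation may lose regiocontrol and put tin on the terminal carbon, the ynol ether may polymerise, n-BuLi may metalate benzylic positions, and the stannane may be protodestannylated on silica.
Fallback, from 10 back to 15, without alkyne or hydrostannation: 10 would be acetylated (Ac2O, pyridine) to the dimer AB acetate F4, converted with KN(SiMe3)2 and (PhO)2P(O)Cl at −78 °C into the ketene acetal diphenyl phosphate F5, and coupled with Bu3SnSnBu3 (Pd(PPh3)4, LiCl, THF, reflux) to give 15 with the tin position fixed by the phosphate.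

Step 10 (and step 16). Discrimination between the two hydroxyls may be insufficient, giving bis-benzylation or alkylation at C2, and the hydroquinone may be oxidised under base.
Fallback, from 15 (with 17) back to 22, differentiating through the carbinol oxygen instead of through hindrance: after addition of the vinyllithium to 17 the lithium alkoxide would be trapped with MOMCl to give the 4-(methoxymethoxy)cyclobutenone F6. Thermolysis in xylene would give the trimer phenol with a free C5 hydroxyl and a C2 methoxymethyl ether F7, benzylation (BnBr, K2CO3) its C5 benzyl ether F8, and HCl in MeOH–THF would release the C2 hydroxyl to give 22, at the cost of one extra step.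

Step 11 (and steps 4 and 17). Coupling of the doubly flanked phenoxide may be slow, so that reductive loss of bromine from 7 or oxidation of the electron-rich phenol by copper and traces of oxygen takes over.
Fallback, from 7 (with 22) back to 23, changing the aryl partner from electrophile to boron nucleophile: 7 would be borylated (Pd(OAc)2, XPhos, B2(OH)4, KOAc, EtOH) to [3,5-bis(benzyloxy)-4-formylphenyl]boronic acid F9, which would be joined to 22 by Chan–Lam coupling (Cu(OAc)2, pyridine, 4 Å sieves, air, CH2Cl2, rt) to give 23.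

Step 12 (and steps 5 and 18). Chemoselectivity may be lost: the peracid may attack the pentaoxygenated ring C at C6 or ring A, or over-oxidise the product phenol.
Fallback, from 22 (with 7) back to 25, so that no oxidation is run on the oligomer: 7 would be oxidised at the monomer stage (mCPBA, then methanolysis) to 4-bromo-2,6-bis(benzyloxy)phenol F10 and protected (MOMCl, i-Pr2NEt) as 5-bromo-1,3-bis(benzyloxy)-2-(methoxymethoxy)benzene F11. F11 would be coupled with 22 under the copper conditions at 110 °C to the tetramer D4 methoxymethyl ether F12, and HCl in MeOH–THF would give 25.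

## Further compounds

F1 | step 9 | 5-bromo-1,2,3-tris(benzyloxy)benzene | Brc1cc(OCc2ccccc2)c(OCc2ccccc2)c(OCc2ccccc2)c1
F2 | step 9 | 6-bromo-2,3,4-tris(benzyloxy)benzaldehyde | O=Cc1c(Br)cc(OCc2ccccc2)c(OCc2ccccc2)c1OCc2ccccc2
F3 | step 9 | trimer ABC aldehyde, formyl at C2, benzyl ethers at C3 to C5 | c9ccccc9COc1cc(OCc9ccccc9)c(Oc2cc(OCc9ccccc9)c(Oc3cc(OCc9ccccc9)c(OCc9ccccc9)c(OCc9ccccc9)c3C=O)c(OCc9ccccc9)c2)c(OCc9ccccc9)c1
F4 | step 7 | dimer AB acetate at the B4 oxygen | c9ccccc9COc1cc(OCc9ccccc9)c(Oc2cc(OCc9ccccc9)c(OC(C)=O)c(OCc9ccccc9)c2)c(OCc9ccccc9)c1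
F5 | step 7 | dimer AB ketene acetal diphenyl phosphate, 1-(dimer AB B4-oxy)vinyl diphenyl phosphate | c9ccccc9COc1cc(OCc9ccccc9)c(Oc2cc(OCc9ccccc9)c(OC(=C)OP(=O)(Oc8ccccc8)Oc8ccccc8)c(OCc9ccccc9)c2)c(OCc9ccccc9)c1
F6 | step 10 | racemic 2,3-bis(benzyloxy)-4-(methoxymethoxy)-4-[1-(dimer AB B4-oxy)vinyl]cyclobut-2-en-1-one | c9ccccc9COc1cc(OCc9ccccc9)c(Oc2cc(OCc9ccccc9)c(OC(=C)C3(OCOC)C(=O)C(OCc9ccccc9)=C3OCc9ccccc9)c(OCc9ccccc9)c2)c(OCc9ccccc9)c1
F7 | step 10 | trimer ABC phenol, free hydroxyl at C5, methoxymethyl ether at C2 | c9ccccc9COc1cc(OCc9ccccc9)c(Oc2cc(OCc9ccccc9)c(Oc3cc(O)c(OCc9ccccc9)c(OCc9ccccc9)c3OCOC)c(OCc9ccccc9)c2)c(OCc9ccccc9)c1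
F8 | step 10 | trimer ABC, benzyl ethers at C3 to C5, methoxymethyl ether at C2 | c9ccccc9COc1cc(OCc9ccccc9)c(Oc2cc(OCc9ccccc9)c(Oc3cc(OCc9ccccc9)c(OCc9ccccc9)c(OCc9ccccc9)c3OCOC)c(OCc9ccccc9)c2)c(OCc9ccccc9)c1
F9 | step 11 | [3,5-bis(benzyloxy)-4-formylphenyl]boronic acid | O=Cc1c(OCc2ccccc2)cc(B(O)O)cc1OCc2ccccc2
F10 | step 12 | 4-bromo-2,6-bis(benzyloxy)phenol | Oc1c(OCc2ccccc2)cc(Br)cc1OCc2ccccc2
F11 | step 12 | 5-bromo-1,3-bis(benzyloxy)-2-(methoxymethoxy)benzene | COCOc1c(OCc2ccccc2)cc(Br)cc1OCc2ccccc2
F12 | step 12 | tetramer ABCD methoxymethyl ether at the D4 oxygen | c9ccccc9COc1cc(OCc9ccccc9)c(Oc2cc(OCc9ccccc9)c(Oc3cc(OCc9ccccc9)c(OCc9ccccc9)c(OCc9ccccc9)c3Oc3cc(OCc9ccccc9)c(OCOC)c(OCc9ccccc9)c3)c(OCc9ccccc9)c2)c(OCc9ccccc9)c1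
A1 | alternative 1 | 4,5-dichloro-1,2,3-trimethoxybenzene | COc1cc(Cl)c(Cl)c(OC)c1OC
A2 | alternative 1 | cyclopentadienyl(4,5-dichloro-1,2,3-trimethoxybenzene)ruthenium hexafluorophosphate | COc1cc(Cl)c(Cl)c(OC)c1OC.c1cc[cH-]c1.[Ru+2].F[P-](F)(F)(F)(F)F
A3 | alternative 1 | 3,4,5-tris(benzyloxy)phenol | Oc1cc(OCc2ccccc2)c(OCc2ccccc2)c(OCc2ccccc2)c1
A4 | alternative 1 | cyclopentadienylruthenium hexafluorophosphate complex, bound at ring E, of the hexamer with methyl ethers at E3 to E5 and thirteen benzyl ethers | c9ccccc9COc1cc(OCc9ccccc9)c(Oc2cc(OCc9ccccc9)c(Oc3cc(OCc9ccccc9)c(OCc9ccccc9)c(OCc9ccccc9)c3Oc3cc(OCc9ccccc9)c(Oc4cc(OC)c(OC)c(OC)c4Oc4cc(OCc9ccccc9)c(OCc9ccccc9)c(OCc9ccccc9)c4)c(OCc9ccccc9)c3)c(OCc9ccccc9)c2)c(OCc9ccccc9)c1.c1cc[cH-]c1.[Ru+2].F[P-](F)(F)(F)(F)F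
A5 | alternative 2 | methyl (E)-3-(benzyloxy)-5-oxo-6-(perbenzylated B-to-F pentamer B1-oxy)hex-2-enoate | COC(=O)/C=C(/OCc9ccccc9)CC(=O)COc2cc(OCc9ccccc9)c(Oc3cc(OCc9ccccc9)c(OCc9ccccc9)c(OCc9ccccc9)c3Oc3cc(OCc9ccccc9)c(Oc4cc(OCc9ccccc9)c(OCc9ccccc9)c(OCc9ccccc9)c4Oc4cc(OCc9ccccc9)c(OCc9ccccc9)c(OCc9ccccc9)c4)c(OCc9ccccc9)c3)c(OCc9ccccc9)c2
A6 | alternative 2 | hexamer with free A2 and A6 hydroxyls and fourteen benzyl ethers | c9ccccc9COc1cc(O)c(Oc2cc(OCc9ccccc9)c(Oc3cc(OCc9ccccc9)c(OCc9ccccc9)c(OCc9ccccc9)c3Oc3cc(OCc9ccccc9)c(Oc4cc(OCc9ccccc9)c(OCc9ccccc9)c(OCc9ccccc9)c4Oc4cc(OCc9ccccc9)c(OCc9ccccc9)c(OCc9ccccc9)c4)c(OCc9ccccc9)c3)c(OCc9ccccc9)c2)c(O)c1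
A7 | alternative 3 | 3-(benzyloxy)-4,5-dibromocyclohexa-3,5-diene-1,2-dione | O=C1C(=O)C(OCc2ccccc2)=C(Br)C(Br)=C1
A8 | alternative 3 | trimer DEF phenol, free hydroxyl at D1, eight benzyl ethers | Oc3cc(OCc9ccccc9)c(Oc4cc(OCc9ccccc9)c(OCc9ccccc9)c(OCc9ccccc9)c4Oc4cc(OCc9ccccc9)c(OCc9ccccc9)c(OCc9ccccc9)c4)c(OCc9ccccc9)c3
A9 | alternative 3 | hexamer with ring C as its C4,C5 o-quinone and fourteen benzyl ethers | O=C1C=C(Oc2c(OCc9ccccc9)cc(Oc3c(OCc9ccccc9)cc(OCc9ccccc9)cc3OCc9ccccc9)cc2OCc9ccccc9)C(Oc3cc(OCc9ccccc9)c(Oc4cc(OCc9ccccc9)c(OCc9ccccc9)c(OCc9ccccc9)c4Oc4cc(OCc9ccccc9)c(OCc9ccccc9)c(OCc9ccccc9)c4)c(OCc9ccccc9)c3)=C(OCc9ccccc9)C1=O
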